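## The problem

Thielavin Z8 (28) is a tridepside: three highly substituted benzene rings joined only by two aryl ester links. It has no stereocenter, so the task is one of position, not of space. Rings A and B are the same 2,4-dihydroxy-3,5,6-trimethylbenzoyl unit, but ring A keeps both hydroxyls free while ring B is acylated on O4 and keeps its chelated O2–H. The two copies therefore need an orthogonal mask on the ring B carboxyl. Each ester carbonyl lies between two ortho substituents and each acylated phenol oxygen lies between two methyl groups, so ordinary acyl transfer is slow at both links. Ring C is a 2,4,5-trimethylresorcinol unit acylated on the more hindered oxygen: O1, between the C2 and C6 methyls, carries the acyl group, while O3, next to the only ring hydrogen (C4–H), is free. Direct acylation of the diol would favour O3. The sensitive parts are the two aryl esters (cleaved or scrambled by strong nucleophiles and hot base), the electron-rich resorcylic acids on the way (prone to protodecarboxylation), and the free C4–H of ring C, which invites C-acylation under acidic acylating conditions. The feature that opens the key step is the pattern of ring C: C4(H)–C5(Me)–C6(Me) with C1–O maps onto a methyl-substituted vinylketene and C2(Me)–C3(O) onto a silyloxypropyne, so a benzannulation should deliver O1 as a free phenol and O3 as a silyl ether in one operation.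

## Retrosynthesis

**Unmasking.** 28 is traced to tri-O-benzyl ether 27 and then to silyl ether 26. Only O–CH2Ph and O–Si bonds are cut. The silyl group on O3 of ring C is dictated by the benzannulation. Benzyl is chosen for the other three oxygens because neutral hydrogenolysis spares the depside esters. Buffered fluoride comes first, so that the last step ends with a filtration.

**Ring B–ring C ester.** The acyl C–O bond between the ring B carbonyl and O1 of ring C is cut, giving acid chloride 24 (from acid 23) and phenoxide 25 (from phenol 12). Cutting the A–B ester first would leave a B–C fragment that needs a temporary group on O4 of ring B. The cut chosen is the most convergent and brings in the product of the key step at the latest point. The forward reaction must acylate a di-ortho-substituted phenoxide with a di-ortho-substituted aroyl chloride on oxygen, not at C4, and must leave the existing A–B ester alone. All other hydroxyls are therefore capped.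

**Ring C (key disconnection).** Phenol 12 is cut at C1–C2, C3–C4 and C1–C6, with C4–C5 traced to a Wolff shift, giving diazo ketone 3 and silyloxyalkyne 7. Starting from the symmetrical-looking resorcinol would require acylating the more hindered oxygen against its intrinsic preference. Here the ketene oxygen becomes the free hindered phenol and the alkyne oxygen the silyl ether, so no selective protection is needed. A pentasubstituted arene is reduced to two acyclic fragments of five and three carbons. The forward reaction needs one thing: the right orientation of the ketene–alkyne (2+2) step.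

**Benzannulation partners.** Diazo ketone 3 is traced to enone 1 by cutting the C=N2 bond (diazo transfer to the activated methyl group). Alkyne 7 is traced to ester 4 through ynolate 6 by cutting one C–C bond (one-carbon homologation with 1,2-shift) and the O–Si bond. Both are single operations on commodity chemicals.

**Ring A–ring B ester.** Acid 23 is traced through benzyl ether 22 to phenol 21, and 21 is cut at the A–B acyl C–O bond to acid 17 and allyl ester 19. The chelated 2-hydroxyl of 19 stays free in the coupling, so acylation goes to the para hydroxyl, and it is benzylated afterwards. The allyl ester is chosen over the methyl ester because zerovalent palladium removes it without touching a diaryl ester or benzyl ethers. A methyl ester would have to be cleaved beside an equally hindered aryl ester.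

**Rings A and B from one ester.** Acid 17 is traced through bis-benzyl ether 16 to ester 15. Allyl ester 19 is traced through acid 18 to the same ester 15. One compound thus supplies both rings, and the only cuts are O–C bonds to protecting groups and the ester O–CH3 bond.

**The fifth ring substituent.** Ester 15 is cut at the C5–CH3 bond, via aldehyde 14, back to atraric acid 13. Compound 13 already carries two of the three methyls and both oxygens, and has a single free ring position, so regiochemistry is automatic.

## Roads not taken

**Alternative 1:** The cut removes all six nuclear methyl groups at C3 and C5 of three orsellinate-type rings and adds a carboxyl to ring C. The target is traced to hexabromide A2, a benzyl-protected tridepside of three 3,5-dibromo-6-methyl-2,4-dioxybenzoate units. In the forward key step zerovalent palladium, generated from Pd(OAc)2 and SPhos, couples all six aryl bromides of A2 with (MeBO)3 to give A1. Hydrogenolysis would give acid A3, and protodecarboxylation of A3 would give 28.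
- Merits: one cheap monomer type serves all three rings; bromination is regiochemically unambiguous; there is no photochemistry and no diazo compound; the C4–H of ring C arises simply by loss of CO2.
- Weak points: each bromide has two ortho neighbours and all six couplings must go to completion. Every protodebromination gives a congener lacking one CH2, which would be very hard to separate from A1. The coupling needs base and heat beside two aryl esters and a benzyl ester. A3 must lose CO2 without ester scrambling, and its ring is less electron-rich than a free resorcylic acid because O4 is acylated. Assembling A2 needs the same orthogonal-carboxyl logistics as the chosen plan, once more for ring C.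
- Comparison: in uniformity of building blocks and in avoiding photochemistry this road is better. The chosen plan sets against it that every methyl group is in place before any ester is formed, that its demanding step is run early on small molecules, and that no late sixfold reaction has to be perfect.

**Alternative 2:** The cut goes through ring B itself, at two C–C bonds. Ester A4 is traced to bis(silyl enol ether) A5, made from a β-keto ester of the ring C phenol A7, and to the three-carbon acid chloride A6. In the forward key step TiCl4 promotes acylation of the diene terminus of A5 by A6, then aldol-type closure of the central diene carbon onto the masked methyl ketone, with loss of methanol and aromatization to A4.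
- Merits: the B–C ester bond is made as an unhindered aliphatic acylation of A7 before ring B exists. This removes the hardest esterification of the whole synthesis, and in that respect the road is clearly better than the chosen plan. Both hydroxyls of ring B appear free, and O4 could then be acylated selectively by the ring A acid.
- Weak points: A7 must still be made with O1 and O3 differentiated, which is exactly the problem the benzannulation solves. Aryl β-keto esters lose phenoxide to an acylketene under the strong base needed to make A5. The cyclocondensation must join a methyl-bearing diene terminus and a tetrasubstituted enol ether into a hexasubstituted ring, with O- versus C-acylation open. TiCl4 meets a benzyl ether.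
- Comparison: the chosen plan accepts a hindered esterification, for which phenoxide–acid chloride and mixed-anhydride couplings are established in depside chemistry. In return its ring-forming step is a known reaction type and also solves the ring C oxygen problem.

**Alternative 3:** The cut removes two C–O bonds, the chelated hydroxyls of rings A and B. Diacetate A8 is traced to A9, in which rings A and B are 4-acyloxy-2,3,5-trimethylbenzoyl units. In the forward key step the divalent ruthenium precatalyst [RuCl2(p-cymene)]2 with PhI(OCOCF3)2 in CF3CO2H/(CF3CO)2O metalates the C–H ortho to each ester carbonyl and oxidizes both positions. Deacetylation of A8 would give 28.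
- Merits: the acids that form the esters have only one ortho substituent, so both esterifications are easier than in the chosen plan. No chelated phenol needs protection. Each ring has a single ortho C–H, so regiochemistry is unambiguous.
- Weak points: the directing groups are aryl esters, weak donors twisted out of plane by the ortho methyl, and each C–H is flanked by a methyl group. The reaction must succeed twice in one molecule. The C4–H of ring C is the most electron-rich C–H in A9 and is open to undirected oxidation by the iodine reagent. The hot acidic anhydride medium can exchange the acetates and scramble the depside esters. Ring C must still be made with differentiated oxygens, and the final deacetylation must spare two aryl esters.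
- Comparison: this road is shorter in protecting-group operations and easier in ester formation. The chosen plan sets against it a key step that is precedented for its substrate class and placed at the start, where failure costs little, instead of an untested double C–H oxidation on the fully assembled triester.

Key step: step 3

Remark on the chemistry: ring positions are numbered as in 28 (ring C: C1 bears the ester oxygen, C3 the free hydroxyl, C4 the hydrogen). Commercial enone 1 is taken as the E isomer; its alkene geometry is lost on aromatization. Intermediates 9 and 11 each have one stereocenter, are racemic and transient; the target has none.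

## Steps

Step 1
Reactants: 1 (E)-3-methylpent-3-en-2-one
Product: 3 (E)-1-diazo-3-methylpent-3-en-2-one, via trifluoroacetyl diketone 2 (not isolated)
Conditions: LiN(SiMe3)2, THF, −78 °C; CF3CO2CH2CF3, −78 °C; aq. HCl work-up; then MsN3, Et3N, H2O (1 equiv), MeCN, rt
Reagents that add atoms: methanesulfonyl azide, CS(=O)(=O)N=[N+]=[N-]
Why: Kinetic deprotonation occurs at the α′ methyl group, Claisen-type trifluoroacetylation activates that carbon, and Regitz-type deacylative (detrifluoroacetylative) diazo transfer gives the α′-diazo enone; this avoids acylating diazomethane with an unsaturated acid chloride, where dipolar addition to the C=C bond interferes.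

Step 2
Reactants: 4 ethyl acetate
Product: 7 1-(triisopropylsilyloxy)prop-1-yne, via dibromo enolate 5 (not isolated), via lithium ynolate 6 (not isolated)
Conditions: CH2Br2, lithium 2,2,6,6-tetramethylpiperidide (LiTMP), THF, −78 °C; then 4; LiN(SiMe3)2; n-BuLi, −78 °C to rt; i-Pr3SiCl, −78 to 0 °C
Reagents that add atoms: dibromomethane, BrCBr; chlorotriisopropylsilane, CC(C)[Si](Cl)(C(C)C)C(C)C
Why: Kowalski ester homologation stopped at the ynolate: LiCHBr2 adds to the ester, the adduct collapses to dibromo enolate 5, bromine–lithium exchange triggers a carbenoid 1,2-shift to ynolate 6, and the bulky silyl chloride silylates oxygen to give the silyl ynol ether.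

Step 3
Reactants: 3 (E)-1-diazo-3-methylpent-3-en-2-one; 7 1-(triisopropylsilyloxy)prop-1-yne
Product: 12 2,5,6-trimethyl-3-(triisopropylsilyloxy)phenol, via vinylketene 8 (not isolated), via vinylcyclobutenone 9 (not isolated), via dienylketene 10 (not isolated), via cyclohexadienone 11 (not isolated)
Conditions: hν (254 nm, low-pressure Hg lamp, Vycor), degassed ClCH2CH2Cl, rt; then 80 °C
Reagents that add atoms: none
Why: Irradiation expels N2 and the alkenyl group migrates to the former diazo carbon (photochemical Wolff rearrangement, forming C4–C5) to give vinylketene 8. The electron-rich alkyne 7 then adds across the ketene C=C bond in a (2+2) cycloaddition, its methyl-bearing carbon bonding to the ketene carbonyl carbon (C1–C2) and its oxygen-bearing carbon to the ketene α-carbon (C3–C4), which closes the four-membered ring of 9. Reversible 4π electrocyclic opening of 9 gives dienylketene 10, and the isomer with the ketene and alkenyl ends cis is drained by thermal disrotatory 6π electrocyclization, which closes the six-membered ring C through C1–C6. Tautomerization of dienone 11 gives the phenol. The closest known reaction type is the photochemical Wolff variant of the Danheiser benzannulation with silyloxyalkynes, which gives resorcinol monosilyl ethers. No stereocenter is set, since the sp3 centers of 9 and 11 disappear on the way. The one selectivity needed is the orientation of the (2+2) step; it is secured by the polarization of the ynol ether (nucleophilic β-carbon) and of the ketene (electrophilic carbonyl carbon). This puts the alkyne methyl between the two oxygens and delivers the hindered O1 as the free phenol and O3 as the silyl ether.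

Step 4
Reactants: 13 methyl 2,4-dihydroxy-3,6-dimethylbenzoate (atraric acid)
Product: 14 methyl 5-formyl-2,4-dihydroxy-3,6-dimethylbenzoate
Conditions: Cl2CHOMe, TiCl4, CH2Cl2, 0 °C to rt; aq. HCl
Reagents that add atoms: dichloromethyl methyl ether, COC(Cl)Cl; water, O
Why: Rieche formylation: TiCl4 binds the phenols and activates the dichloromethyl ether, substitution can occur only at C5, the single free ring carbon and ortho to the 4-hydroxyl, and hydrolysis of the α-chloro ether gives the aldehyde.

Step 5
Reactants: 14 methyl 5-formyl-2,4-dihydroxy-3,6-dimethylbenzoate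
Product: 15 methyl 2,4-dihydroxy-3,5,6-trimethylbenzoate
Conditions: Et3SiH, CF3CO2H, rt
Reagents that add atoms: none
Why: Ionic hydrogenation: the protonated aldehyde, flanked by an ortho and a para hydroxyl, gives a strongly stabilized benzylic cation that takes hydride from the silane twice and ends at the methyl group; the ester is inert and the fully substituted ring cannot be alkylated by the cation.

Step 6
Reactants: 15 methyl 2,4-dihydroxy-3,5,6-trimethylbenzoate
Product: 16 methyl 2,4-bis(benzyloxy)-3,5,6-trimethylbenzoate
Conditions: BnBr (excess), K2CO3, DMF, 60 °C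
Reagents that add atoms: benzyl bromide, BrCc1ccccc1
Why: Twofold Williamson etherification; the chelated 2-hydroxyl needs excess bromide and warming, conditions that leave the hindered methyl ester untouched.

Step 7
Reactants: 16 methyl 2,4-bis(benzyloxy)-3,5,6-trimethylbenzoate
Product: 17 2,4-bis(benzyloxy)-3,5,6-trimethylbenzoic acid
Conditions: KOH, DMSO/H2O, 100 °C; then aq. HCl
Reagents that add atoms: potassium hydroxide, [K+].[OH-]
Why: Saponification of a di-ortho-substituted methyl benzoate with poorly solvated hydroxide in hot aqueous DMSO; aryl benzyl ethers survive, and the acid has no free ortho or para hydroxyl, so it does not decarboxylate on acidification.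

Step 8
Reactants: 15 methyl 2,4-dihydroxy-3,5,6-trimethylbenzoate
Product: 18 2,4-dihydroxy-3,5,6-trimethylbenzoic acid
Conditions: conc. H2SO4, 0 °C to rt; poured onto ice
Reagents that add atoms: water, O
Why: Acid-catalysed unimolecular ester hydrolysis (AAc1): the di-ortho-substituted, electron-rich ester ionizes in cold sulfuric acid to an acylium ion that water captures on quenching; the ring has no free position to sulfonate and the cold quench limits protodecarboxylation.

Step 9
Reactants: 18 2,4-dihydroxy-3,5,6-trimethylbenzoic acid
Product: 19 prop-2-en-1-yl 2,4-dihydroxy-3,5,6-trimethylbenzoate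
Conditions: allyl bromide, KHCO3, DMF, rt
Reagents that add atoms: allyl bromide, C=CCBr
Why: Carboxylate O-alkylation (SN2 on allyl bromide): hydrogen carbonate deprotonates only the carboxylic acid, so neither phenol is allylated, and hindrance at the carbonyl carbon is irrelevant.

Step 10
Reactants: 17 2,4-bis(benzyloxy)-3,5,6-trimethylbenzoic acid; 19 prop-2-en-1-yl 2,4-dihydroxy-3,5,6-trimethylbenzoate
Product: 21 prop-2-en-1-yl 4-{[2,4-bis(benzyloxy)-3,5,6-trimethylbenzoyl]oxy}-2-hydroxy-3,5,6-trimethylbenzoate, via mixed anhydride 20 (not isolated)
Conditions: (CF3CO)2O, toluene, rt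
Reagents that add atoms: none
Why: Depside coupling through the mixed trifluoroacetic anhydride and the acylium ion derived from it, the standard activation for di-ortho-substituted benzoic acids; the hydroxyl para to the ester reacts because the ortho hydroxyl is hydrogen-bonded to the ester carbonyl and more shielded.

Step 11
Reactants: 21 prop-2-en-1-yl 4-{[2,4-bis(benzyloxy)-3,5,6-trimethylbenzoyl]oxy}-2-hydroxy-3,5,6-trimethylbenzoate
Product: 22 prop-2-en-1-yl 2-(benzyloxy)-4-{[2,4-bis(benzyloxy)-3,5,6-trimethylbenzoyl]oxy}-3,5,6-trimethylbenzoate
Conditions: BnBr, K2CO3, DMF, 50 °C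
Reagents that add atoms: benzyl bromide, BrCc1ccccc1
Why: Williamson etherification of the remaining chelated phenol; carbonate at this temperature should not attack the hindered diaryl ester or the allyl ester.

Step 12
Reactants: 22 prop-2-en-1-yl 2-(benzyloxy)-4-{[2,4-bis(benzyloxy)-3,5,6-trimethylbenzoyl]oxy}-3,5,6-trimethylbenzoate
Product: 23 2-(benzyloxy)-4-{[2,4-bis(benzyloxy)-3,5,6-trimethylbenzoyl]oxy}-3,5,6-trimethylbenzoic acid
Conditions: Pd(PPh3)4 (5 mol %), morpholine, THF, rt; dilute acid work-up
Reagents that add atoms: none
Why: Tsuji–Trost deallylation: zerovalent palladium ionizes the allyl ester to a π-allyl complex and the carboxylate, and morpholine takes up the allyl group; benzyl ethers and the aryl ester are inert.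

Step 13
Reactants: 23 2-(benzyloxy)-4-{[2,4-bis(benzyloxy)-3,5,6-trimethylbenzoyl]oxy}-3,5,6-trimethylbenzoic acid; 12 2,5,6-trimethyl-3-(triisopropylsilyloxy)phenol
Product: 26 2,5,6-trimethyl-3-(triisopropylsilyloxy)phenyl 2-(benzyloxy)-4-{[2,4-bis(benzyloxy)-3,5,6-trimethylbenzoyl]oxy}-3,5,6-trimethylbenzoate, via acid chloride 24 (not isolated), via sodium phenoxide 25 (not isolated)
Conditions: 23, (COCl)2, cat. DMF, CH2Cl2, 0 °C to rt, evaporated; 12, NaH, THF, 0 °C; combined in THF, 0 to 60 °C
Reagents that add atoms: none
Why: Acyl substitution of an aroyl chloride by a preformed sodium phenoxide (anhydrous Schotten–Baumann-type O-acylation); the hard phenoxide oxygen is acylated in preference to C4, the acid chloride is far more electrophilic than the existing diaryl ester, and every other hydroxyl is capped so that only O1 of ring C can react.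

Step 14
Reactants: 26 2,5,6-trimethyl-3-(triisopropylsilyloxy)phenyl 2-(benzyloxy)-4-{[2,4-bis(benzyloxy)-3,5,6-trimethylbenzoyl]oxy}-3,5,6-trimethylbenzoate
Product: 27 3-hydroxy-2,5,6-trimethylphenyl 2-(benzyloxy)-4-{[2,4-bis(benzyloxy)-3,5,6-trimethylbenzoyl]oxy}-3,5,6-trimethylbenzoate
Conditions: Bu4NF, AcOH, THF, 0 °C
Reagents that add atoms: none
Why: Fluoride cleavage of an aryl silyl ether, driven by the Si–F bond; acetic acid keeps the liberated phenol protonated so that it cannot attack either aryl ester.

Step 15
Reactants: 27 3-hydroxy-2,5,6-trimethylphenyl 2-(benzyloxy)-4-{[2,4-bis(benzyloxy)-3,5,6-trimethylbenzoyl]oxy}-3,5,6-trimethylbenzoate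
Product: 28 thielavin Z8
Conditions: H2 (1 atm), Pd/C (10% Pd on carbon), EtOAc, rt
Reagents that add atoms: none
Why: Hydrogenolysis of three aryl benzyl ethers over palladium under neutral conditions, which leave the aryl esters and the aromatic rings untouched.

## Compound list

1 | (E)-3-methylpent-3-en-2-one | C/C=C(\C)C(C)=O | starting material
2 | (E)-1,1,1-trifluoro-5-methylhept-5-ene-2,4-dione | C/C=C(\C)C(=O)CC(=O)C(F)(F)F | intermediate (not isolated)
3 | (E)-1-diazo-3-methylpent-3-en-2-one | C/C=C(\C)C(=O)C=[N+]=[N-] | intermediate
4 | ethyl acetate | CCOC(C)=O | starting material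
5 | lithium 1,1-dibromoprop-1-en-2-olate | CC([O-])=C(Br)Br.[Li+] | intermediate (not isolated)
6 | lithium prop-1-yn-1-olate | CC#C[O-].[Li+] | intermediate (not isolated)
7 | 1-(triisopropylsilyloxy)prop-1-yne | CC#CO[Si](C(C)C)(C(C)C)C(C)C | intermediate
8 | (E)-3-methylpenta-1,3-dien-1-one (vinylketene) | C/C=C(\C)C=C=O | intermediate (not isolated)
9 | 4-[(E)-but-2-en-2-yl]-2-methyl-3-(triisopropylsilyloxy)cyclobut-2-en-1-one (racemic) | C/C=C(\C)C1C(=O)C(C)=C1O[Si](C(C)C)(C(C)C)C(C)C | intermediate (not isolated)
10 | (3E,5E)-2,5-dimethyl-3-(triisopropylsilyloxy)hepta-1,3,5-trien-1-one (dienylketene) | O=C=C(C)/C(O[Si](C(C)C)(C(C)C)C(C)C)=C\C(C)=C\C | intermediate (not isolated)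
11 | 2,5,6-trimethyl-3-(triisopropylsilyloxy)cyclohexa-2,4-dien-1-one (racemic) | CC1C(C)=CC(O[Si](C(C)C)(C(C)C)C(C)C)=C(C)C1=O | intermediate (not isolated)
12 | 2,5,6-trimethyl-3-(triisopropylsilyloxy)phenol | Cc1cc(O[Si](C(C)C)(C(C)C)C(C)C)c(C)c(O)c1C | intermediate
13 | methyl 2,4-dihydroxy-3,6-dimethylbenzoate (atraric acid) | COC(=O)c1c(C)cc(O)c(C)c1O | starting material
14 | methyl 5-formyl-2,4-dihydroxy-3,6-dimethylbenzoate | COC(=O)c1c(C)c(C=O)c(O)c(C)c1O | intermediate
15 | methyl 2,4-dihydroxy-3,5,6-trimethylbenzoate | COC(=O)c1c(C)c(C)c(O)c(C)c1O | intermediate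
16 | methyl 2,4-bis(benzyloxy)-3,5,6-trimethylbenzoate | COC(=O)c1c(C)c(C)c(OCc2ccccc2)c(C)c1OCc1ccccc1 | intermediate
17 | 2,4-bis(benzyloxy)-3,5,6-trimethylbenzoic acid | OC(=O)c1c(C)c(C)c(OCc2ccccc2)c(C)c1OCc1ccccc1 | intermediate
18 | 2,4-dihydroxy-3,5,6-trimethylbenzoic acid | OC(=O)c1c(C)c(C)c(O)c(C)c1O | intermediate
19 | prop-2-en-1-yl 2,4-dihydroxy-3,5,6-trimethylbenzoate | C=CCOC(=O)c1c(C)c(C)c(O)c(C)c1O | intermediate
20 | 2,4-bis(benzyloxy)-3,5,6-trimethylbenzoic trifluoroacetic anhydride | Cc1c(C)c(OCc2ccccc2)c(C)c(OCc2ccccc2)c1C(=O)OC(=O)C(F)(F)F | intermediate (not isolated)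
21 | prop-2-en-1-yl 4-{[2,4-bis(benzyloxy)-3,5,6-trimethylbenzoyl]oxy}-2-hydroxy-3,5,6-trimethylbenzoate | C=CCOC(=O)c1c(C)c(C)c(OC(=O)c2c(C)c(C)c(OCc3ccccc3)c(C)c2OCc2ccccc2)c(C)c1O | intermediate
22 | prop-2-en-1-yl 2-(benzyloxy)-4-{[2,4-bis(benzyloxy)-3,5,6-trimethylbenzoyl]oxy}-3,5,6-trimethylbenzoate | C=CCOC(=O)c1c(C)c(C)c(OC(=O)c2c(C)c(C)c(OCc3ccccc3)c(C)c2OCc2ccccc2)c(C)c1OCc1ccccc1 | intermediate
23 | 2-(benzyloxy)-4-{[2,4-bis(benzyloxy)-3,5,6-trimethylbenzoyl]oxy}-3,5,6-trimethylbenzoic acid | OC(=O)c1c(C)c(C)c(OC(=O)c2c(C)c(C)c(OCc3ccccc3)c(C)c2OCc2ccccc2)c(C)c1OCc1ccccc1 | intermediate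
24 | 2-(benzyloxy)-4-{[2,4-bis(benzyloxy)-3,5,6-trimethylbenzoyl]oxy}-3,5,6-trimethylbenzoyl chloride | ClC(=O)c1c(C)c(C)c(OC(=O)c2c(C)c(C)c(OCc3ccccc3)c(C)c2OCc2ccccc2)c(C)c1OCc1ccccc1 | intermediate (not isolated)
25 | sodium 2,5,6-trimethyl-3-(triisopropylsilyloxy)phenoxide | Cc1cc(O[Si](C(C)C)(C(C)C)C(C)C)c(C)c([O-])c1C.[Na+] | intermediate (not isolated)
26 | 2,5,6-trimethyl-3-(triisopropylsilyloxy)phenyl 2-(benzyloxy)-4-{[2,4-bis(benzyloxy)-3,5,6-trimethylbenzoyl]oxy}-3,5,6-trimethylbenzoate | Cc1cc(O[Si](C(C)C)(C(C)C)C(C)C)c(C)c(OC(=O)c2c(C)c(C)c(OC(=O)c3c(C)c(C)c(OCc4ccccc4)c(C)c3OCc3ccccc3)c(C)c2OCc2ccccc2)c1C | intermediate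
27 | 3-hydroxy-2,5,6-trimethylphenyl 2-(benzyloxy)-4-{[2,4-bis(benzyloxy)-3,5,6-trimethylbenzoyl]oxy}-3,5,6-trimethylbenzoate (tri-O-benzyl thielavin Z8) | Cc1cc(O)c(C)c(OC(=O)c2c(C)c(C)c(OC(=O)c3c(C)c(C)c(OCc4ccccc4)c(C)c3OCc3ccccc3)c(C)c2OCc2ccccc2)c1C | intermediate
28 | thielavin Z8, 3-hydroxy-2,5,6-trimethylphenyl 4-[(2,4-dihydroxy-3,5,6-trimethylbenzoyl)oxy]-2-hydroxy-3,5,6-trimethylbenzoate | Cc1cc(O)c(C)c(OC(=O)c2c(C)c(C)c(OC(=O)c3c(C)c(C)c(O)c(C)c3O)c(C)c2O)c1C | target

## Step count and least certain steps

Total: 15 steps. Longest linear sequence: 10 steps, from 13 to 28 through steps 4, 5, 8, 9, 10, 11, 12, 13, 14 and 15. The ring A branch (steps 6, 7) and the ring C branch (steps 1, 2, 3) join it at steps 10 and 13.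

**Step 3 (key step).** The most likely failure is loss of vinylketene 8 before the alkyne captures it: dimerization, or esterification by the product phenol. Incomplete thermal conversion of cyclobutenone 9, or secondary photochemistry of the product under 254 nm light, would add to this. The fallback keeps the same cascade and the same bonds but makes the ketene without light or a diazo compound. It sets out from alkyne 7. 3,4-Dimethylcyclobut-2-en-1-one F1 would be obtained in one operation from propyne and the keteniminium salt of N,N-dimethylpropanamide, by (2+2) cycloaddition and hydrolysis. Heating F1 with 7 in toluene at 80–110 °C should open it slowly to the same ketene 8, which is held at low concentration in the presence of the alkyne. The route is rejoined at phenol 12 through 9, 10 and 11.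

**Step 10.** The acyl transfer may be slow, since the accepting hydroxyl lies between two methyl groups and is deactivated by the para ester. Competing processes are loss of the ortho benzyl group from the acylium ion and acylation of the chelated hydroxyl. The fallback removes the choice between hydroxyls and sets out from acids 18 and 17. Acid 18 with acetone, (CF3CO)2O and CF3CO2H should give the acetonide 7-hydroxy-2,2,5,6,8-pentamethyl-4H-1,3-benzodioxin-4-one F2, in which the chelated hydroxyl and the carboxyl are tied together and one hydroxyl is left. Acylation of F2 with 17 (mixed anhydride, or acid chloride and NaH) would give 2,2,5,6,8-pentamethyl-4-oxo-4H-1,3-benzodioxin-7-yl 2,4-bis(benzyloxy)-3,5,6-trimethylbenzoate F3. Irradiation of F3 at 300 nm in the presence of allyl alcohol should release acetone and an ortho-quinone ketene, which the alcohol traps to give 21, where the route is rejoined.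

**Step 13.** This is a doubly hindered esterification. The likely failure is slow addition of the flanked phenoxide to the flanked acid chloride, which lets decomposition of 24 or acyl exchange at the A–B ester compete. The fallback replaces the crowded tetrahedral pathway by a linear, unhindered ketene. It sets out from 18 and 17, through F2 and F3 as described for step 10, and from phenol 12. Irradiation of F3 at 300 nm with 12 should give 2,5,6-trimethyl-3-(triisopropylsilyloxy)phenyl 4-{[2,4-bis(benzyloxy)-3,5,6-trimethylbenzoyl]oxy}-2-hydroxy-3,5,6-trimethylbenzoate F4. Buffered fluoride would then give 3-hydroxy-2,5,6-trimethylphenyl 4-{[2,4-bis(benzyloxy)-3,5,6-trimethylbenzoyl]oxy}-2-hydroxy-3,5,6-trimethylbenzoate F5, and hydrogenolysis of F5 rejoins the route at 28. This sequence is shorter than the main line. It is held in reserve because photochemical acylation of a di-ortho-substituted phenol is less tested than the phenoxide method, and because aryl esters can undergo photo-Fries cleavage under irradiation.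

**Step 8.** The resorcylic acid may lose CO2 by ipso-protonation during quenching or isolation. The fallback avoids the free acid and sets out from ester 15 and acid 17. Coupling under the conditions of step 10 should give methyl 4-{[2,4-bis(benzyloxy)-3,5,6-trimethylbenzoyl]oxy}-2-hydroxy-3,5,6-trimethylbenzoate F6. Benzylation as in step 11 would give methyl 2-(benzyloxy)-4-{[2,4-bis(benzyloxy)-3,5,6-trimethylbenzoyl]oxy}-3,5,6-trimethylbenzoate F7. Cleavage of the methyl ester by SN2 attack of iodide on the methyl group (LiI, pyridine, reflux) would leave the aryl ester alone, since iodide attacks carbon only at the O–CH3 group, and the route is rejoined at acid 23. The price is a selectivity question between the methyl ester and the benzyl ethers, which the allyl ester of the main line avoids.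

## Further compounds

F1 | step 3 | 3,4-dimethylcyclobut-2-en-1-one (racemic) | CC1C(C)=CC1=O
F2 | step 10 | 7-hydroxy-2,2,5,6,8-pentamethyl-4H-1,3-benzodioxin-4-one | Cc1c(O)c(C)c2OC(C)(C)OC(=O)c2c1C
F3 | step 10 | 2,2,5,6,8-pentamethyl-4-oxo-4H-1,3-benzodioxin-7-yl 2,4-bis(benzyloxy)-3,5,6-trimethylbenzoate | Cc1c(OC(=O)c2c(C)c(C)c(OCc3ccccc3)c(C)c2OCc2ccccc2)c(C)c2OC(C)(C)OC(=O)c2c1C
F4 | step 13 | 2,5,6-trimethyl-3-(triisopropylsilyloxy)phenyl 4-{[2,4-bis(benzyloxy)-3,5,6-trimethylbenzoyl]oxy}-2-hydroxy-3,5,6-trimethylbenzoate | Cc1cc(O[Si](C(C)C)(C(C)C)C(C)C)c(C)c(OC(=O)c2c(C)c(C)c(OC(=O)c3c(C)c(C)c(OCc4ccccc4)c(C)c3OCc3ccccc3)c(C)c2O)c1C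
F5 | step 13 | 3-hydroxy-2,5,6-trimethylphenyl 4-{[2,4-bis(benzyloxy)-3,5,6-trimethylbenzoyl]oxy}-2-hydroxy-3,5,6-trimethylbenzoate | Cc1cc(O)c(C)c(OC(=O)c2c(C)c(C)c(OC(=O)c3c(C)c(C)c(OCc4ccccc4)c(C)c3OCc3ccccc3)c(C)c2O)c1C
F6 | step 8 | methyl 4-{[2,4-bis(benzyloxy)-3,5,6-trimethylbenzoyl]oxy}-2-hydroxy-3,5,6-trimethylbenzoate | COC(=O)c1c(C)c(C)c(OC(=O)c2c(C)c(C)c(OCc3ccccc3)c(C)c2OCc2ccccc2)c(C)c1O
F7 | step 8 | methyl 2-(benzyloxy)-4-{[2,4-bis(benzyloxy)-3,5,6-trimethylbenzoyl]oxy}-3,5,6-trimethylbenzoate | COC(=O)c1c(C)c(C)c(OC(=O)c2c(C)c(C)c(OCc3ccccc3)c(C)c2OCc2ccccc2)c(C)c1OCc1ccccc1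
A1 | alternative 1 | benzyl 2-(benzyloxy)-4-{[2-(benzyloxy)-4-{[2,4-bis(benzyloxy)-3,5,6-trimethylbenzoyl]oxy}-3,5,6-trimethylbenzoyl]oxy}-3,5,6-trimethylbenzoate | Cc1c(C)c(OCc2ccccc2)c(C)c(OCc2ccccc2)c1C(=O)Oc1c(C)c(C)c(C(=O)Oc2c(C)c(C)c(C(=O)OCc3ccccc3)c(OCc3ccccc3)c2C)c(OCc2ccccc2)c1C
A2 | alternative 1 | benzyl 2-(benzyloxy)-4-{[2-(benzyloxy)-4-{[2,4-bis(benzyloxy)-3,5-dibromo-6-methylbenzoyl]oxy}-3,5-dibromo-6-methylbenzoyl]oxy}-3,5-dibromo-6-methylbenzoate | Cc1c(Br)c(OCc2ccccc2)c(Br)c(OCc2ccccc2)c1C(=O)Oc1c(Br)c(C)c(C(=O)Oc2c(Br)c(C)c(C(=O)OCc3ccccc3)c(OCc3ccccc3)c2Br)c(OCc2ccccc2)c1Br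
A3 | alternative 1 | 4-({4-[(2,4-dihydroxy-3,5,6-trimethylbenzoyl)oxy]-2-hydroxy-3,5,6-trimethylbenzoyl}oxy)-2-hydroxy-3,5,6-trimethylbenzoic acid | Cc1c(C)c(O)c(C)c(O)c1C(=O)Oc1c(C)c(C)c(C(=O)Oc2c(C)c(C)c(C(=O)O)c(O)c2C)c(O)c1C
A4 | alternative 2 | 3-(benzyloxy)-2,5,6-trimethylphenyl 2,4-dihydroxy-3,5,6-trimethylbenzoate | Cc1cc(OCc2ccccc2)c(C)c(OC(=O)c2c(C)c(C)c(O)c(C)c2O)c1C
A5 | alternative 2 | 1-[3-(benzyloxy)-2,5,6-trimethylphenoxy]-1,3-bis(trimethylsilyloxy)penta-1,3-diene (double-bond geometry not defined) | CC=C(O[Si](C)(C)C)C=C(O[Si](C)(C)C)Oc1c(C)c(C)cc(OCc2ccccc2)c1C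
A6 | alternative 2 | 3-methoxy-2-methylbut-2-enoyl chloride (double-bond geometry not defined) | COC(C)=C(C)C(Cl)=O
A7 | alternative 2 | 3-(benzyloxy)-2,5,6-trimethylphenol | Cc1cc(OCc2ccccc2)c(C)c(O)c1C
A8 | alternative 3 | 3-acetoxy-2,5,6-trimethylphenyl 4-[(4-acetoxy-2-hydroxy-3,5,6-trimethylbenzoyl)oxy]-2-hydroxy-3,5,6-trimethylbenzoate | CC(=O)Oc1c(C)c(O)c(C(=O)Oc2c(C)c(O)c(C(=O)Oc3c(C)c(OC(C)=O)cc(C)c3C)c(C)c2C)c(C)c1C
A9 | alternative 3 | 3-acetoxy-2,5,6-trimethylphenyl 4-[(4-acetoxy-2,3,5-trimethylbenzoyl)oxy]-2,3,5-trimethylbenzoate | CC(=O)Oc1c(C)cc(C(=O)Oc2c(C)cc(C(=O)Oc3c(C)c(OC(C)=O)cc(C)c3C)c(C)c2C)c(C)c1C
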